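The rate constants were drawn at random within sensible limits; the flask was simulated.

Early on, a molecule of reagent in these flasks meets three takers, and I follow it to see which one gets it.

| setting | autumn | midnight | spring |
|---|---|---|---|
| starting material | 0.17 M | 0.17 M | 0.17 M |
| partner | 0.221 M | 0.221 M | 0.221 M |
| reagent | 0.340 M | 0.680 M | 1.40 M |
| protic impurity | 0.0340 M | 0.0340 M | 0.0340 M |
| time | 12 h | 12 h | 12 h |

    starting material + reagent → open intermediate (k1 = 6.1 × 10⁻⁵ L mol⁻¹ s⁻¹)
    reagent + partner → second intermediate (k2 = 8.0 × 10⁻⁵ L mol⁻¹ s⁻¹)
    open intermediate + second intermediate → product (k3 = 2.7 × 10⁻⁴ L mol⁻¹ s⁻¹)
    starting material + product ⇌ idle adduct, settled at all times (K4 = 8.9 L mol⁻¹)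
    reagent + protic impurity → quenched reagent (k5 = 1.4 × 10⁻⁴ L mol⁻¹ s⁻¹)

- a species is counted by the starting material in it: one idle adduct counts as two
- amounts and yields of product count idle adduct too
- in an amount of product, one idle adduct counts as one product
- run time (autumn): 12 h

- which of these there is most of at the end, counted by the starting material in it, autumn (starting material / open intermediate / product)
- which of these there is most of at the end, counted by the starting material in it, midnight (starting material / open intermediate / product)
- which of these there is most of at the end, counted by the starting material in it, spring (starting material / open intermediate / product)
- how much there is at the end of the one of these that leads, in percent of the starting material charged: autumn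
- how much there is at the end of the one of these that leads, in percent of the starting material charged: midnight
- how much there is at the end of the one of these that leads, in percent of the starting material charged: spring

At the fork, each taker's chance goes as its rate constant times its concentration, and [reagent] cancels. Just after the start, the molecule goes to the starting material with chance 31.6%, to the partner with 53.9% and to the protic impurity with 14.5%. The step that joins the two intermediates uses no reagent, so my ledger has three entries: one reagent per starting material, one per partner, one per protic impurity. Paid in full, they sum to 0.425 M, and I call this sum the reagent demand. Autumn is charged below it, short by 0.0850 M, so there reagent is the limiting reagent. Midnight closes its books with a surplus of 0.255 M, and spring with 0.975 M.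

The books close slowly, though. In autumn, step 1 alone, with the other concentrations as charged, halves the starting material in 9.3 h, and the run is 12 h. Holding each reagent charge constant in a plain first-order decay by step 1 gives 40.8% of starting material not yet opened for autumn, 16.7% for midnight and 2.50% for spring. My reckoning stops there: I commit to starting material leading in autumn and losing the lead by midnight, and I have no percentages for product.

The forecast goes further. It names starting material for autumn at 52%, product for midnight at 35% and product for spring at 58%, and its grounds open with “Step 4 is treated as a fast equilibrium”.

The flasks give starting material in autumn at 51.7%, product at midnight at 36.0% and product in spring at 58.3%, so the forecast stands within its margins.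

Against the demand of 0.425 M, midnight's reagent after 120 h stands at 37.9% of its charge, 0.258 M, beside the surplus of 0.255 M. The neighbouring flask is midnight charged with 0.14 M of protic impurity; its demand is 0.531 M, and its surplus is smaller, 0.149 M. After 12.0 h that neighbour holds 0.128 M of quenched reagent, against 0.0319 M at midnight, and 41% of its reagent charge. Its product, at 32.7%, still stands above its starting material, at 28.2%.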